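**Plan**
1. Numbering: ring A (five-membered) is C1 (quaternary, methyl)–C2–C3–C4 (OH, isopropyl)–C5 (H). Ring B (seven-membered) is C5–C6 (ester oxygen)–C7–C8 (methyl)=C9–C10 (ketone)–C1.
2. Retrosynthesis: cut the C6–O acyl bond and the C8–CH3 bond, then take C9 out of ring B (bonds C9–C10 and C8–C9). C9 is the only carbon between C8 and the C10 ketone and the other α-carbon, C1, is quaternary, so ring B is the cyclohexanone C1–C5–C6–C7–C8–C10 plus one inserted carbon, and only C8 can migrate.
3. The cyclohexanone is cut at the C10 oxygen (allylic oxidation), C1–CH3, C8–C10 and C6–C7, and ring A at C1=C5. This leads to (S)-terpinen-4-ol, whose ring methyl becomes C10.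
4. Forward: ring A by aldol condensation, then the six-membered ring by vinyl addition and 6π closure, then the angular methyl and the 1,4-dione. Ring B follows by one-carbon ring expansion, then the enone, the C8 methyl and the ester.
5. Stereochemistry: C4 comes from (S)-terpinen-4-ol. The C1 methyl and H-5 enter anti to the C4 isopropyl group (cuprate addition, enolate protonation). C6 is set by hydride attack on the convex face.

Key step: step 12

Remark: commercial (S)-terpinen-4-ol is assumed to be of high enantiomeric purity; β denotes the face of ring A that carries the C1 methyl, H-5 and the C4 oxygen in the target, α the opposite face.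

Step 1
Reactants: 1 (S)-terpinen-4-ol
Product: 2 (S)-terpinen-4-ol triethylsilyl ether
Conditions: Et3SiOTf, 2,6-lutidine, CH2Cl2, −78 → 0 °C
Reagents that add atoms: triethylsilyl trifluoromethanesulfonate, CC[Si](CC)(CC)OS(=O)(=O)C(F)(F)F
Why: Silyl ether formation with a silyl triflate protects the hindered tertiary alcohol, which would otherwise lie β to the aldehyde of 3 and invite retro-aldol cleavage or dehydration in step 2.

Step 2
Reactants: 2 (S)-terpinen-4-ol triethylsilyl ether
Product: 4 ring A enal (C1=C5 with CHO on C5 and the C10 methyl on C1), via keto-aldehyde 3 (not isolated)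
Conditions: O3, CH2Cl2, −78 °C; Me2S, −78 °C → rt; then piperidine (cat.), AcOH (cat.), benzene, 60 °C
Reagents that add atoms: ozone, [O-][O+]=O
Why: Ozonolysis cleaves the trisubstituted alkene to keto-aldehyde 3, and amine-catalysed intramolecular aldol condensation (the aldehyde enamine attacks the methyl ketone in a 5-exo closure, then water is lost) forms ring A with C1=C5, as is usual for 6-oxoheptanals; C4 is untouched and the ring methyl of 1 now sits on C1 as the future C10.

Step 3
Reactants: 4 ring A enal; 5 vinylmagnesium bromide
Product: 6 divinyl carbinol (both C6 epimers)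
Conditions: CH2=CHMgBr, THF, −78 °C; then sat. aq. NH4Cl
Reagents that add atoms: none
Why: Grignard 1,2-addition to the hindered enal brings in C7 and C8; the new C6 carbinol centre is of no consequence because it is oxidised in step 4.

Step 4
Reactants: 6 divinyl carbinol
Product: 7 cross-conjugated dienone (cyclopentenyl vinyl ketone)
Conditions: Dess–Martin periodinane, CH2Cl2, 0 °C → rt
Reagents that add atoms: none
Why: Dess–Martin oxidation of the doubly allylic alcohol gives the divinyl ketone under conditions that are neither basic nor strongly acidic, so the vinyl ketone and the silyl ether survive.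

Step 5
Reactants: 7 cross-conjugated dienone
Product: 8 bicyclic enone (C6 ketone conjugated to the ring-fusion alkene C1=C5)
Conditions: KOt-Bu (0.2 equiv), t-BuOH–THF, 0 °C → rt
Reagents that add atoms: none
Why: Reversible γ-deprotonation at the C10 methyl gives a 3-oxido-hexatriene held s-cis about C1–C5 by ring A, which closes by disrotatory 6π-electrocyclisation to form C8–C10 (formally an intramolecular vinylogous Michael addition), and protonation at C7 gives the conjugated enone; the competing C2 dienolate is locked s-trans and can only revert.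

Step 6
Reactants: 8 bicyclic enone
Product: 9 cis-fused angular-methyl ketone (Me-1, H-5 and O-4 all β; C6 ketone)
Conditions: Me2CuLi (from CuI and MeLi), Et2O, −40 → 0 °C; then AcOH, THF, −78 °C
Reagents that add atoms: lithium dimethylcuprate, [Li+].C[Cu-]C
Why: Conjugate addition of the cuprate to the tetrasubstituted enone should deliver methyl to C1 on the β-face, anti to the isopropyl group, which is taken as the larger of the two C4 substituents flanking the alkene; kinetic protonation of the lithium enolate at C5 from the same face then gives the cis ring fusion.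

Step 7
Reactants: 9 cis-fused angular-methyl ketone
Product: 11 cyclohexenone (C7=C8 enone), via silyl enol ether 10 (not isolated)
Conditions: LiN(i-Pr)2 (LDA), THF, −78 °C; Me3SiCl; then Pd(OAc)2, MeCN, rt
Reagents that add atoms: none
Why: Kinetic deprotonation occurs at the C7 methylene rather than at the hindered C5 methine, and Saegusa–Ito dehydrogenation of the silyl enol ether (palladium enolate, β-hydride elimination from C8) gives the C7=C8 enone without touching C5.

Step 8
Reactants: 11 cyclohexenone
Product: 12 ene-1,4-dione (C6 and C10 ketones, C7=C8)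
Conditions: Pd(OH)2/C (cat.), t-BuOOH, K2CO3 (cat.), CH2Cl2, 0 °C → rt
Reagents that add atoms: tert-butyl hydroperoxide, CC(C)(C)OO
Why: Palladium-catalysed allylic oxidation of an enone with t-BuOOH (γ-hydrogen abstraction, peroxide formation, loss of t-BuOH) converts the only γ-methylene, C10, into a ketone, as in the oxidation of isophorone-type enones to ene-1,4-diones; C1 is quaternary, so the ene-dione cannot tautomerise to a hydroquinone.

Step 9
Reactants: 12 ene-1,4-dione
Product: 13 cis-fused 1,4-diketone
Conditions: H2 (1 atm), Pd/C, EtOAc, rt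
Reagents that add atoms: none
Why: Heterogeneous hydrogenation saturates the electron-poor C7=C8 bond chemoselectively and leaves both ketones and the silyl ether.

Step 10
Reactants: 13 cis-fused 1,4-diketone
Product: 14 hydroxy ketone (C6–OH α, C10 ketone)
Conditions: LiBH(s-Bu)3 (L-Selectride), THF, −78 °C; then H2O
Reagents that add atoms: none
Why: The bulky hydride should reduce the C6 ketone, whose α-carbon C5 carries a hydrogen on the open β-face, in preference to the C10 ketone flanked by quaternary C1, and attack from that convex β-face (ring A and its isopropyl group screen the α-face) sets the C6 hydroxyl α, trans to H-5.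

Step 11
Reactants: 14 hydroxy ketone
Product: 15 cis-hydrindanone bis-silyl ether (C6–OSiMe2t-Bu, C4–OSiEt3, C10 ketone)
Conditions: t-BuMe2SiOTf, 2,6-lutidine, CH2Cl2, −78 → 0 °C
Reagents that add atoms: tert-butyldimethylsilyl trifluoromethanesulfonate, CC(C)(C)[Si](C)(C)OS(=O)(=O)C(F)(F)F
Why: Silylation of the hindered secondary alcohol with a silyl triflate and a weak pyridine base masks the hydroxyl for the Lewis acid and amide base steps that follow, without enolising the ketone.

Step 12
Reactants: 15 cis-hydrindanone bis-silyl ether; 16 trimethylsilyldiazomethane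
Product: 18 cis-fused cycloheptanone (ring B saturated), via α-silyl ketone 17 (not isolated)
Conditions: Me3Al, Me3SiCHN2, CH2Cl2, −78 → −20 °C; then 1 M HCl, THF, 0 °C
Reagents that add atoms: none
Why: Me3Al binds the C10 carbonyl, the diazo carbon of 16 adds to it, and the β-aluminoxy diazonium loses N2 with a 1,2-shift of C8 from C10 to the new carbon C9 (bonds C9–C10 and C8–C9), giving α-silyl ketone 17, which is protodesilylated on acidic work-up. The closest known reaction type is the Lewis acid-promoted homologation of cyclic ketones with trimethylsilyldiazomethane, a Tiffeneau–Demjanov-type ring expansion. Ring B arises not by cyclisation but by enlargement of the six-membered ring C1–C5–C6–C7–C8–C10 through this single 1,2-alkyl shift. No stereocentre is created in 18 (C9 ends as CH2), and C1, C4, C5 and C6 are not touched because C1 does not migrate and nothing is enolised at low temperature. The step needs migration of C8 rather than C1: C8 is an unsubstituted methylene and C1 is quaternary, and in the aluminate adduct carrying the bulky C-silyl group the less substituted carbon is the one that reaches the anti-periplanar alignment with the departing N2. The single α-branch keeps the carbonyl accessible, and the silyl group on C9 of 17 suppresses a second insertion.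

Step 13
Reactants: 18 cis-fused cycloheptanone
Product: 20 cycloheptenone (C8=C9 enone), via silyl enol ether 19 (not isolated)
Conditions: LiN(i-Pr)2 (LDA), THF, −78 °C; Me3SiCl; then Pd(OAc)2, MeCN, rt
Reagents that add atoms: none
Why: Enolisation can only occur toward C9 because C1 is quaternary, and Saegusa–Ito dehydrogenation then places the alkene at C8=C9.

Step 14
Reactants: 20 cycloheptenone
Product: 22 β-methyl enone (C8 methyl, C8=C9), via silyl enol ether 21 (not isolated)
Conditions: Me2CuLi, Me3SiCl, THF, −78 °C; then Pd(OAc)2, MeCN, rt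
Reagents that add atoms: lithium dimethylcuprate, [Li+].C[Cu-]C
Why: Cuprate conjugate addition to the unhindered β-carbon C8 with in situ silylation gives the regiodefined enol ether 21 (its C8 configuration is irrelevant), and a second Saegusa–Ito dehydrogenation with β-hydride loss from C8 restores the C8=C9 alkene, now carrying the methyl group.

Step 15
Reactants: 22 β-methyl enone
Product: 23 enone diol (C4–OH, C6–OH)
Conditions: HF·pyridine, THF, 0 °C → rt
Reagents that add atoms: none
Why: Fluoride cleaves both silyl ethers under acidic conditions, which avoids γ-deprotonation of the enone and loss of the C6 oxygen.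

Step 16
Reactants: 23 enone diol; 24 4-methoxybenzoyl chloride
Product: 25 target 4-methoxybenzoate
Conditions: 4-MeOC6H4COCl, DMAP (cat.), pyridine, CH2Cl2, 0 °C → rt
Reagents that add atoms: none
Why: DMAP-catalysed acylation takes place only at the secondary C6 hydroxyl, the tertiary C4 hydroxyl being inert under these conditions.

**Compound list**
1 | (S)-terpinen-4-ol | CC1=CC[C@](O)(C(C)C)CC1 | starting material
2 | (S)-terpinen-4-ol triethylsilyl ether | CC1=CC[C@](O[Si](CC)(CC)CC)(C(C)C)CC1 | intermediate
3 | keto-aldehyde, 3-isopropyl-6-oxo-3-(triethylsilyloxy)heptanal (C4 as in 1) | O=CC[C@](O[Si](CC)(CC)CC)(C(C)C)CCC(C)=O | intermediate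
4 | ring A enal, 2-methyl-5-isopropyl-5-(triethylsilyloxy)cyclopent-1-ene-1-carbaldehyde (C4 as in 1) | CC1=C(C=O)[C@](O[Si](CC)(CC)CC)(C(C)C)CC1 | intermediate
5 | vinylmagnesium bromide | C=C[Mg]Br | starting material
6 | divinyl carbinol, 1-(cyclopentenyl)prop-2-en-1-ol from 4 (both C6 epimers) | CC1=C(C(O)C=C)[C@](O[Si](CC)(CC)CC)(C(C)C)CC1 | intermediate
7 | cross-conjugated dienone, 1-(cyclopentenyl)prop-2-en-1-one | CC1=C(C(=O)C=C)[C@](O[Si](CC)(CC)CC)(C(C)C)CC1 | intermediate
8 | bicyclic enone (C6 ketone, C1=C5 alkene, C4 silyloxy and isopropyl) | O=C1CCCC2=C1[C@](O[Si](CC)(CC)CC)(C(C)C)CC2 | intermediate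
9 | cis-fused angular-methyl ketone (Me-1 β, H-5 β, O-4 β, C6 ketone) | O=C2CCC[C@@]3(C)CC[C@@](O[Si](CC)(CC)CC)(C(C)C)[C@@H]23 | intermediate
10 | trimethylsilyl enol ether of 9 (C6=C7) | C[Si](C)(C)OC2=CCC[C@@]3(C)CC[C@@](O[Si](CC)(CC)CC)(C(C)C)[C@@H]23 | intermediate
11 | cyclohexenone (C6 ketone, C7=C8) | O=C2C=CC[C@@]3(C)CC[C@@](O[Si](CC)(CC)CC)(C(C)C)[C@@H]23 | intermediate
12 | ene-1,4-dione (C6 and C10 ketones, C7=C8) | O=C2C=CC(=O)[C@@]3(C)CC[C@@](O[Si](CC)(CC)CC)(C(C)C)[C@@H]23 | intermediate
13 | cis-fused 1,4-diketone (C6 and C10 ketones) | O=C2CCC(=O)[C@@]3(C)CC[C@@](O[Si](CC)(CC)CC)(C(C)C)[C@@H]23 | intermediate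
14 | hydroxy ketone (C6–OH α, C10 ketone) | O[C@H]2CCC(=O)[C@@]3(C)CC[C@@](O[Si](CC)(CC)CC)(C(C)C)[C@@H]23 | intermediate
15 | cis-hydrindanone bis-silyl ether (C6–OSiMe2t-Bu α, C4–OSiEt3 β, C10 ketone) | CC(C)(C)[Si](C)(C)O[C@H]2CCC(=O)[C@@]3(C)CC[C@@](O[Si](CC)(CC)CC)(C(C)C)[C@@H]23 | intermediate
16 | trimethylsilyldiazomethane | C[Si](C)(C)C=[N+]=[N-] | starting material
17 | α-silyl ketone (18 with Me3Si on C9, either configuration) | CC(C)(C)[Si](C)(C)O[C@H]2CCC([Si](C)(C)C)C(=O)[C@@]3(C)CC[C@@](O[Si](CC)(CC)CC)(C(C)C)[C@@H]23 | intermediate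
18 | cis-fused cycloheptanone (ring B: C5–C6–C7–C8–C9–C10–C1, C10 ketone) | CC(C)(C)[Si](C)(C)O[C@H]2CCCC(=O)[C@@]3(C)CC[C@@](O[Si](CC)(CC)CC)(C(C)C)[C@@H]23 | intermediate
19 | trimethylsilyl enol ether of 18 (C9=C10) | CC(C)(C)[Si](C)(C)O[C@H]2CCC=C(O[Si](C)(C)C)[C@@]3(C)CC[C@@](O[Si](CC)(CC)CC)(C(C)C)[C@@H]23 | intermediate
20 | cycloheptenone (C8=C9, C10 ketone) | CC(C)(C)[Si](C)(C)O[C@H]2CC=CC(=O)[C@@]3(C)CC[C@@](O[Si](CC)(CC)CC)(C(C)C)[C@@H]23 | intermediate
21 | trimethylsilyl enol ether of the C8-methyl ketone (C9=C10, either C8 epimer) | CC(C)(C)[Si](C)(C)O[C@H]2CC(C)C=C(O[Si](C)(C)C)[C@@]3(C)CC[C@@](O[Si](CC)(CC)CC)(C(C)C)[C@@H]23 | intermediate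
22 | β-methyl enone bis-silyl ether (C8 methyl, C8=C9, C10 ketone) | CC(C)(C)[Si](C)(C)O[C@H]2CC(C)=CC(=O)[C@@]3(C)CC[C@@](O[Si](CC)(CC)CC)(C(C)C)[C@@H]23 | intermediate
23 | enone diol (C4–OH β, C6–OH α) | O[C@H]2CC(C)=CC(=O)[C@@]3(C)CC[C@@](O)(C(C)C)[C@@H]23 | intermediate
24 | 4-methoxybenzoyl chloride | COc1ccc(C(=O)Cl)cc1 | starting material
25 | target, C6 4-methoxybenzoate of 23 | COc1ccc(C(=O)O[C@H]2CC(C)=CC(=O)[C@@]3(C)CC[C@@](O)(C(C)C)[C@@H]23)cc1 | target

**Step count and risks**

Total step count: 16 (one-pot sequences with a non-isolated intermediate count as one step). Longest linear sequence: 16 steps from 1.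

Step 6 is the most exposed. The two C4 substituents that flank the enone (OSiEt3 on the β-face, isopropyl on the α-face) may not differ enough in effective size, so methyl transfer to C1 may show poor facial selectivity, and protonation at C5 may not follow the same face. The fallback sets out from 8. HF·pyridine removes the silyl group to give the hydroxy enone F1. Its lithium alkoxide (MeLi, one equivalent) is then treated with Me2CuLi, so that the bare alkoxide is clearly the small flank and can anchor the cuprate on the β-face; a cold AcOH quench gives the β-hydroxy ketone F2. Immediate silylation with Et3SiOTf and 2,6-lutidine at −78 °C, before any base can trigger retro-aldol cleavage, returns to the route at 9.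

Step 5 comes second. The trienolate may fail to close, either because anionic polymerisation of the vinyl ketone outruns the electrocyclisation or because the enolate geometry about C5–C6 is unfavourable. The fallback sets out from 4 and builds the same ring by cycloaddition. γ-Deprotonation of 4 at the C10 methyl with KN(SiMe3)2 and silylation with Me3SiCl gives the exocyclic 1-silyloxy diene F3, which is locked s-cis. Diels–Alder reaction with phenyl vinyl sulfone gives the cycloadduct F4, and K2CO3 in MeOH frees the allylic alcohol F5. Dess–Martin oxidation gives the β-keto sulfone F6, and reductive desulfonylation with aluminium amalgam (Al/Hg) returns to the route at 8.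

Step 10 comes third. Chemoselectivity between the two ring ketones may be lost (hydride also attacks C10), or C5 may epimerise in the 1,4-diketone before reduction is complete. The fallback sets out from 13. HF·pyridine gives the hydroxy diketone F7. Hydroxyl-directed reduction with Me4NBH(OAc)3 in AcOH–MeCN at −20 °C delivers hydride from boron bound at O-4 to the β-face of the C6 carbonyl only, under acidic conditions that prevent retro-aldol cleavage and epimerisation, and gives the diol F8. t-BuMe2SiCl with imidazole silylates only the secondary hydroxyl to give the mono-silyl ether F9, and Et3SiOTf with 2,6-lutidine returns to the route at 15.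

**Further compounds**
F1 | step 6 | hydroxy enone (8 without the silyl group) | O=C1CCCC2=C1[C@](O)(C(C)C)CC2
F2 | step 6 | β-hydroxy ketone (9 without the silyl group) | O=C2CCC[C@@]3(C)CC[C@@](O)(C(C)C)[C@@H]23
F3 | step 5 | exocyclic 1-silyloxy diene from 4 (C1=CH2, C5=C6H–OSiMe3) | C=C1CC[C@@](O[Si](CC)(CC)CC)(C(C)C)C1=CO[Si](C)(C)C
F4 | step 5 | Diels–Alder adduct (C6–OSiMe3, C7–SO2Ph, C1=C5) | C[Si](C)(C)OC1C(S(=O)(=O)c2ccccc2)CCC2=C1[C@](O[Si](CC)(CC)CC)(C(C)C)CC2
F5 | step 5 | allylic alcohol (C6–OH, C7–SO2Ph) | OC1C(S(=O)(=O)c2ccccc2)CCC2=C1[C@](O[Si](CC)(CC)CC)(C(C)C)CC2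
F6 | step 5 | β-keto sulfone (C6 ketone, C7–SO2Ph) | O=C1C(S(=O)(=O)c2ccccc2)CCC2=C1[C@](O[Si](CC)(CC)CC)(C(C)C)CC2
F7 | step 10 | hydroxy diketone (13 without the silyl group) | O=C2CCC(=O)[C@@]3(C)CC[C@@](O)(C(C)C)[C@@H]23
F8 | step 10 | diol ketone (C4–OH β, C6–OH α, C10 ketone) | O[C@H]2CCC(=O)[C@@]3(C)CC[C@@](O)(C(C)C)[C@@H]23
F9 | step 10 | C6 tert-butyldimethylsilyl ether with free C4–OH | CC(C)(C)[Si](C)(C)O[C@H]2CCC(=O)[C@@]3(C)CC[C@@](O)(C(C)C)[C@@H]23
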